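## Retrosynthetic overview

1. Target 26 is a (2R,3R)-2,3-dibenzylbutane-1,4-diol in which one benzyl group is C5 of a trans-(2S,3R)-2-aryl-3-(hydroxymethyl)-7-methoxy-2,3-dihydrobenzofuran; the closing operations are purely reductive (lactone acetal to diol, dithiane to CH2, O-benzyl to OH).
2. Enabling feature: the chain HOCH2–CH–CH–CH2OH, oxygenated at both ends, is a latent five-membered lactone (carbonyl C2 and acetal C5 of a furan-2(5H)-one ring). The CH that must bond to the benzofuranyl CH2 is therefore the α-carbon of a lactone enolate and its neighbour the β-carbon of a butenolide. The CH2 partner is a benzylic carbon para to ring oxygen O1 on the benzo ring of the dihydrobenzofuran, hence a strong SN2 electrophile.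
3. Key disconnection: the benzylic CH2–CH(α) bond, formed in a three-component tandem conjugate addition–enolate benzylation of (5R)-5-menthyloxyfuran-2(5H)-one 20 with lithiated dithiane 21 and bromide 18. Two C–C bonds and both butanediol stereocentres are relayed from the single acetal stereocentre.
4. Bromide 18: benzo ring bought (methyl vanillate); arylacetic acid by Claisen rearrangement and alkene cleavage; C3 by an Evans syn-aldol; C2 set trans by substrate control when the dihydrofuran ring closes through benzylic C–O cyclisation.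
5. Ring order: dihydrofuran ring closed (step 8, the only ring made) → bought lactone ring used as stereochemical template (step 13) → lactone ring opened to the diol (step 14).

Key step: step 13

Remarks on the chemistry and naming:
- Assumption: (5R)-5-(l-menthyloxy)furan-2(5H)-one 20 is taken as a purchasable single diastereomer derived from (−)-menthol.
- Abbreviations used in names: Ar = 4-(benzyloxy)-3-methoxyphenyl; Men = (1R,2S,5R)-2-isopropyl-5-methylcyclohexyl; BF = (2S,3R)-2-[4-(benzyloxy)-3-methoxyphenyl]-3-[(benzyloxy)methyl]-7-methoxy-2,3-dihydro-1-benzofuran-5-yl.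

## Route

Step 1
Reactants: 1 methyl 4-hydroxy-3-methoxybenzoate (methyl vanillate)
Product: 2 methyl 3-methoxy-4-(prop-2-en-1-yloxy)benzoate
Conditions: allyl bromide, K2CO3, acetone, reflux
Reagents that add atoms: allyl bromide C=CCBr
Why: Williamson etherification of the phenoxide with an allylic bromide is fast and O-selective under these conditions and involves no stereocentre.

Step 2
Reactants: 2 methyl 3-methoxy-4-(prop-2-en-1-yloxy)benzoate
Product: 3 methyl 4-hydroxy-3-methoxy-5-(prop-2-en-1-yl)benzoate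
Conditions: N,N-diethylaniline, 200 °C
Reagents that add atoms: none
Why: The thermal aromatic Claisen rearrangement (a [3,3]-sigmatropic shift followed by tautomerisation) delivers the allyl group to the only free ortho position, because the other ortho carbon carries OMe and the para carbon carries the ester.

Step 3
Reactants: 3 methyl 4-hydroxy-3-methoxy-5-(prop-2-en-1-yl)benzoate
Product: 4 methyl 3-methoxy-4-(methoxymethoxy)-5-(prop-2-en-1-yl)benzoate
Conditions: MOMCl, iPr2NEt, CH2Cl2, 0 °C → rt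
Reagents that add atoms: chloromethyl methyl ether COCCl
Why: Base-mediated O-alkylation gives a MOM acetal that should survive ozonolysis, chlorite oxidation, boron enolisation and borohydride and is cleaved later by the same acid that closes the dihydrofuran ring.

Step 4
Reactants: 4 methyl 3-methoxy-4-(methoxymethoxy)-5-(prop-2-en-1-yl)benzoate
Product: 6 2-[3-methoxy-5-(methoxycarbonyl)-2-(methoxymethoxy)phenyl]acetic acid, via arylacetaldehyde 5 (not isolated)
Conditions: O3, CH2Cl2/MeOH, −78 °C; Me2S; then NaClO2, NaH2PO4, 2-methylbut-2-ene, t-BuOH/H2O, rt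
Reagents that add atoms: ozone [O-][O+]=O; sodium chlorite [Na+].[O-]Cl=O
Why: Ozonolysis of the terminal alkene (far more reactive towards ozone than the ester-deactivated arene) with reductive work-up gives the arylacetaldehyde, which is oxidised at once under buffered Pinnick conditions that leave the MOM ether and the methyl ester alone.

Step 5
Reactants: 6 2-[3-methoxy-5-(methoxycarbonyl)-2-(methoxymethoxy)phenyl]acetic acid; 7 (4S)-4-benzyl-1,3-oxazolidin-2-one
Product: 9 methyl 3-{2-[(4S)-4-benzyl-2-oxo-1,3-oxazolidin-3-yl]-2-oxoethyl}-5-methoxy-4-(methoxymethoxy)benzoate, via mixed pivalic anhydride 8 (not isolated)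
Conditions: PivCl, Et3N, THF, −20 °C; then 7, LiCl, rt
Reagents that add atoms: pivaloyl chloride CC(C)(C)C(=O)Cl (its atoms stay only in intermediate 8)
Why: N-Acylation of the oxazolidinone through the mixed pivalic anhydride with LiCl/Et3N activation is the standard mild loading of an Evans auxiliary, and attack occurs at the less hindered arylacetyl carbonyl.

Step 6
Reactants: 9 methyl 3-{2-[(4S)-4-benzyl-2-oxo-1,3-oxazolidin-3-yl]-2-oxoethyl}-5-methoxy-4-(methoxymethoxy)benzoate; 10 4-(benzyloxy)-3-methoxybenzaldehyde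
Product: 12 methyl 3-{(2S,3S)-1-[(4S)-4-benzyl-2-oxo-1,3-oxazolidin-3-yl]-3-[4-(benzyloxy)-3-methoxyphenyl]-3-hydroxy-1-oxopropan-2-yl}-5-methoxy-4-(methoxymethoxy)benzoate, via Z-boron enolate 11 (not isolated)
Conditions: Bu2BOTf, iPr2NEt, CH2Cl2, −78 → 0 °C; 10, −78 → 0 °C; pH 7 buffer, MeOH, 30% H2O2
Reagents that add atoms: dibutylboron triflate CCCCB(CCCC)OS(=O)(=O)C(F)(F)F (its atoms stay only in intermediate 11)
Why: In this Evans boron aldol reaction the Z-enolate reacts through a closed Zimmerman–Traxler chair on the face away from the auxiliary benzyl group to give the syn (2S,3S) adduct, so the α-carbon (the future C3 of the dihydrobenzofuran) is set by the auxiliary while the carbinol configuration is of no consequence for step 8.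

Step 7
Reactants: 12 methyl 3-{(2S,3S)-1-[(4S)-4-benzyl-2-oxo-1,3-oxazolidin-3-yl]-3-[4-(benzyloxy)-3-methoxyphenyl]-3-hydroxy-1-oxopropan-2-yl}-5-methoxy-4-(methoxymethoxy)benzoate
Product: 13 methyl 3-{(1S,2R)-1-[4-(benzyloxy)-3-methoxyphenyl]-1,3-dihydroxypropan-2-yl}-5-methoxy-4-(methoxymethoxy)benzoate
Conditions: NaBH4, THF/H2O, 0 °C → rt
Reagents that add atoms: none
Why: Borohydride reduction of the activated exocyclic imide carbonyl (reductive removal of an Evans auxiliary) gives the primary alcohol and returns 7, while the less electrophilic methyl benzoate and the MOM ether should be untouched and the stereocentre, no longer α to a carbonyl, cannot epimerise.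

Step 8
Reactants: 13 methyl 3-{(1S,2R)-1-[4-(benzyloxy)-3-methoxyphenyl]-1,3-dihydroxypropan-2-yl}-5-methoxy-4-(methoxymethoxy)benzoate
Product: 15 methyl (2S,3R)-2-[4-(benzyloxy)-3-methoxyphenyl]-3-(hydroxymethyl)-7-methoxy-2,3-dihydro-1-benzofuran-5-carboxylate, via free phenol 14 (not isolated)
Conditions: HCl, MeOH, 40 °C
Reagents that add atoms: none
Why: Acid-catalysed methanolysis of the MOM acetal frees the ortho phenol, and ionisation of the para-benzyloxy-stabilised benzylic alcohol then allows SN1-type five-membered ring closure by the phenol oxygen (the phenylcoumaran cyclisation of lignin chemistry), which should place the C2 aryl group trans to the C3 CH2OH group under substrate and thermodynamic control from the fixed C3 centre whatever the carbinol configuration was.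

Step 9
Reactants: 15 methyl (2S,3R)-2-[4-(benzyloxy)-3-methoxyphenyl]-3-(hydroxymethyl)-7-methoxy-2,3-dihydro-1-benzofuran-5-carboxylate
Product: 16 methyl (2S,3R)-2-[4-(benzyloxy)-3-methoxyphenyl]-3-[(benzyloxy)methyl]-7-methoxy-2,3-dihydro-1-benzofuran-5-carboxylate
Conditions: NaH, BnBr, Bu4NI (cat.), THF/DMF, 0 °C → rt
Reagents that add atoms: benzyl bromide BrCc1ccccc1
Why: Williamson benzylation of the primary alkoxide masks the only O–H that would quench the enolate in step 13, with a group that leaves in the final hydrogenolysis together with the phenolic benzyl ethers.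

Step 10
Reactants: 16 methyl (2S,3R)-2-[4-(benzyloxy)-3-methoxyphenyl]-3-[(benzyloxy)methyl]-7-methoxy-2,3-dihydro-1-benzofuran-5-carboxylate
Product: 17 {(2S,3R)-2-[4-(benzyloxy)-3-methoxyphenyl]-3-[(benzyloxy)methyl]-7-methoxy-2,3-dihydro-1-benzofuran-5-yl}methanol (BF-methanol)
Conditions: LiAlH4, THF, 0 °C
Reagents that add atoms: none
Why: Hydride reduction of the aryl methyl ester to the benzylic alcohol is unproblematic because the ethers and the dihydrobenzofuran ring are inert to LiAlH4.

Step 11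
Reactants: 17 BF-methanol
Product: 18 (2S,3R)-2-[4-(benzyloxy)-3-methoxyphenyl]-3-[(benzyloxy)methyl]-5-(bromomethyl)-7-methoxy-2,3-dihydro-1-benzofuran (BF-methyl bromide)
Conditions: CBr4, PPh3, CH2Cl2, 0 °C
Reagents that add atoms: carbon tetrabromide BrC(Br)(Br)Br
Why: Appel bromination converts the primary benzylic alcohol into the bromide under neutral conditions that spare the acid-sensitive benzylic C2–O1 bond, and the electron-rich bromide is used directly.

Step 12
Reactants: 10 4-(benzyloxy)-3-methoxybenzaldehyde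
Product: 19 2-[4-(benzyloxy)-3-methoxyphenyl]-1,3-dithiane
Conditions: HS(CH2)3SH, BF3·OEt2 (cat.), CH2Cl2, 0 °C → rt
Reagents that add atoms: propane-1,3-dithiol SCCCS
Why: Lewis-acid-catalysed dithioacetalisation of the aromatic aldehyde gives the dithiane needed for umpolung of the guaiacyl benzylic carbon.

Step 13
Reactants: 19 2-[4-(benzyloxy)-3-methoxyphenyl]-1,3-dithiane; 20 (5R)-5-(Men-oxy)furan-2(5H)-one; 18 BF-methyl bromide
Product: 23 (3R,4R,5R)-3-(BF-methyl)-4-(2-Ar-1,3-dithian-2-yl)-5-(Men-oxy)oxolan-2-one, via lithiated dithiane 21 (not isolated), via lithium enolate 22 (not isolated)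
Conditions: 19, n-BuLi, THF, −78 → −20 °C; 20, −78 °C; then 18, DMPU, −78 → −20 °C
Reagents that add atoms: n-butyllithium [Li]CCCC (its lithium stays only in intermediates 21 and 22)
Why: The soft, aryl-stabilised 2-lithio-1,3-dithiane 21 adds 1,4 to butenolide 20 on the face anti to the C5 menthyloxy group, which sets C4 and gives lithium enolate 22; the enolate is then C-benzylated by SN2 attack on bromide 18 on the face anti to the bulky C4 dithianyl group, which forms the CH2–CH bond and sets C3 trans to C4. The closest known reaction type is the tandem conjugate addition–enolate alkylation of 5-alkoxyfuran-2(5H)-ones with lithiated dithianes and benzylic bromides used for trans-dibenzylbutyrolactone lignans. No ring is closed in this step; the existing lactone ring serves only as the rigid template. Both new stereocentres are under substrate control relayed from the single acetal stereocentre at C5 (bought with (−)-menthol), and the two stereocentres of 18 are spectators. The step needs 1,4- over 1,2-addition (secured by the delocalised dithiane anion and the acylal-type carbonyl), and C-alkylation without proton transfer or double alkylation (secured by the lithium enolate in THF/DMPU, the highly SN2-reactive para-alkoxybenzylic bromide, the absence of any acidic C–H or O–H in 18 because its CH2OH is a benzyl ether, and the hindered tertiary α-carbon of the product).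

Step 14
Reactants: 23 (3R,4R,5R)-3-(BF-methyl)-4-(2-Ar-1,3-dithian-2-yl)-5-(Men-oxy)oxolan-2-one
Product: 24 (2R,3R)-2-(BF-methyl)-3-(2-Ar-1,3-dithian-2-yl)butane-1,4-diol
Conditions: LiAlH4, THF, 0 °C → reflux
Reagents that add atoms: none
Why: LiAlH4 reduces the lactone carbonyl and, after collapse of the resulting hemiacetal, the aldehyde released from the acetal carbon, so both termini become CH2OH with loss of menthol (reductive opening of a 5-alkoxybutyrolactone to a 1,4-diol), and neither stereocentre should be touched because the transient aldehydes are reduced faster than they enolise.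

Step 15
Reactants: 24 (2R,3R)-2-(BF-methyl)-3-(2-Ar-1,3-dithian-2-yl)butane-1,4-diol
Product: 25 (2R,3R)-2-(Ar-methyl)-3-(BF-methyl)butane-1,4-diol
Conditions: NiCl2·6H2O, NaBH4, MeOH/THF, 0 °C → rt
Reagents that add atoms: none
Why: Nickel boride formed in situ cleaves both benzylic C–S bonds reductively (desulfurisation of a dithioacetal to CH2) under conditions that are expected to spare benzyl ethers and the free diol.

Step 16
Reactants: 25 (2R,3R)-2-(Ar-methyl)-3-(BF-methyl)butane-1,4-diol
Product: 26 (2R,3R)-2-(4-hydroxy-3-methoxybenzyl)-3-{[(2S,3R)-2-(4-hydroxy-3-methoxyphenyl)-3-(hydroxymethyl)-7-methoxy-2,3-dihydro-1-benzofuran-5-yl]methyl}butane-1,4-diol (CNP0256425.1)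
Conditions: H2 (1 atm), 10% Pd/C, EtOAc/MeOH, rt
Reagents that add atoms: none
Why: Catalytic hydrogenolysis removes the two aryl benzyl ethers and the primary alkyl benzyl ether in one operation, while the cyclic secondary benzylic C2–O1 bond of the phenylcoumaran is expected to survive neutral Pd/C at ambient pressure as in related dihydrobenzofuran neolignans, and no stereocentre is touched.

## Compound list

1 | methyl 4-hydroxy-3-methoxybenzoate (methyl vanillate) | COC(=O)c1ccc(O)c(OC)c1 | starting material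
2 | methyl 3-methoxy-4-(prop-2-en-1-yloxy)benzoate | COC(=O)c1ccc(OCC=C)c(OC)c1 | intermediate
3 | methyl 4-hydroxy-3-methoxy-5-(prop-2-en-1-yl)benzoate | COC(=O)c1cc(CC=C)c(O)c(OC)c1 | intermediate
4 | methyl 3-methoxy-4-(methoxymethoxy)-5-(prop-2-en-1-yl)benzoate | COC(=O)c1cc(CC=C)c(OCOC)c(OC)c1 | intermediate
5 | methyl 3-methoxy-4-(methoxymethoxy)-5-(2-oxoethyl)benzoate (formed in situ) | COC(=O)c1cc(CC=O)c(OCOC)c(OC)c1 | intermediate
6 | 2-[3-methoxy-5-(methoxycarbonyl)-2-(methoxymethoxy)phenyl]acetic acid | COC(=O)c1cc(CC(=O)O)c(OCOC)c(OC)c1 | intermediate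
7 | (4S)-4-benzyl-1,3-oxazolidin-2-one | O=C1N[C@@H](Cc2ccccc2)CO1 | starting material
8 | mixed anhydride of 6 with pivalic acid (formed in situ) | COC(=O)c1cc(CC(=O)OC(=O)C(C)(C)C)c(OCOC)c(OC)c1 | intermediate
9 | methyl 3-{2-[(4S)-4-benzyl-2-oxo-1,3-oxazolidin-3-yl]-2-oxoethyl}-5-methoxy-4-(methoxymethoxy)benzoate | COC(=O)c1cc(CC(=O)N2[C@@H](Cc3ccccc3)COC2=O)c(OCOC)c(OC)c1 | intermediate
10 | 4-(benzyloxy)-3-methoxybenzaldehyde | COc1cc(C=O)ccc1OCc1ccccc1 | starting material
11 | Z-dibutylboron enolate of 9 (formed in situ) | CCCCB(CCCC)O/C(=C\c1cc(C(=O)OC)cc(OC)c1OCOC)N1[C@@H](Cc2ccccc2)COC1=O | intermediate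
12 | methyl 3-{(2S,3S)-1-[(4S)-4-benzyl-2-oxo-1,3-oxazolidin-3-yl]-3-[4-(benzyloxy)-3-methoxyphenyl]-3-hydroxy-1-oxopropan-2-yl}-5-methoxy-4-(methoxymethoxy)benzoate | COC(=O)c1cc([C@H](C(=O)N2[C@@H](Cc3ccccc3)COC2=O)[C@H](O)c2ccc(OCc3ccccc3)c(OC)c2)c(OCOC)c(OC)c1 | intermediate
13 | methyl 3-{(1S,2R)-1-[4-(benzyloxy)-3-methoxyphenyl]-1,3-dihydroxypropan-2-yl}-5-methoxy-4-(methoxymethoxy)benzoate | COC(=O)c1cc([C@H](CO)[C@H](O)c2ccc(OCc3ccccc3)c(OC)c2)c(OCOC)c(OC)c1 | intermediate
14 | methyl 3-{(1S,2R)-1-[4-(benzyloxy)-3-methoxyphenyl]-1,3-dihydroxypropan-2-yl}-4-hydroxy-5-methoxybenzoate (formed in situ) | COC(=O)c1cc([C@H](CO)[C@H](O)c2ccc(OCc3ccccc3)c(OC)c2)c(O)c(OC)c1 | intermediate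
15 | methyl (2S,3R)-2-[4-(benzyloxy)-3-methoxyphenyl]-3-(hydroxymethyl)-7-methoxy-2,3-dihydro-1-benzofuran-5-carboxylate | COC(=O)c1cc(OC)c2c(c1)[C@H](CO)[C@@H](c1ccc(OCc3ccccc3)c(OC)c1)O2 | intermediate
16 | methyl (2S,3R)-2-[4-(benzyloxy)-3-methoxyphenyl]-3-[(benzyloxy)methyl]-7-methoxy-2,3-dihydro-1-benzofuran-5-carboxylate | COC(=O)c1cc(OC)c2c(c1)[C@H](COCc1ccccc1)[C@@H](c1ccc(OCc3ccccc3)c(OC)c1)O2 | intermediate
17 | {(2S,3R)-2-[4-(benzyloxy)-3-methoxyphenyl]-3-[(benzyloxy)methyl]-7-methoxy-2,3-dihydro-1-benzofuran-5-yl}methanol | OCc1cc(OC)c2c(c1)[C@H](COCc1ccccc1)[C@@H](c1ccc(OCc3ccccc3)c(OC)c1)O2 | intermediate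
18 | (2S,3R)-2-[4-(benzyloxy)-3-methoxyphenyl]-3-[(benzyloxy)methyl]-5-(bromomethyl)-7-methoxy-2,3-dihydro-1-benzofuran | BrCc1cc(OC)c2c(c1)[C@H](COCc1ccccc1)[C@@H](c1ccc(OCc3ccccc3)c(OC)c1)O2 | intermediate
19 | 2-[4-(benzyloxy)-3-methoxyphenyl]-1,3-dithiane | COc1cc(C2SCCCS2)ccc1OCc1ccccc1 | intermediate
20 | (5R)-5-{[(1R,2S,5R)-2-isopropyl-5-methylcyclohexyl]oxy}furan-2(5H)-one | O=C1C=C[C@H](O[C@@H]2C[C@H](C)CC[C@H]2C(C)C)O1 | starting material
21 | 2-[4-(benzyloxy)-3-methoxyphenyl]-2-lithio-1,3-dithiane (formed in situ) | [Li]C1(c2ccc(OCc3ccccc3)c(OC)c2)SCCCS1 | intermediate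
22 | lithium enolate of (4R,5R)-4-(2-Ar-1,3-dithian-2-yl)-5-(Men-oxy)oxolan-2-one (formed in situ) | [Li]OC1=C[C@@H](C2(c3ccc(OCc4ccccc4)c(OC)c3)SCCCS2)[C@H](O[C@@H]2C[C@H](C)CC[C@H]2C(C)C)O1 | intermediate
23 | (3R,4R,5R)-3-(BF-methyl)-4-(2-Ar-1,3-dithian-2-yl)-5-(Men-oxy)oxolan-2-one | O=C1[C@H](Cc2cc(OC)c3c(c2)[C@H](COCc2ccccc2)[C@@H](c2ccc(OCc4ccccc4)c(OC)c2)O3)[C@@H](C2(c3ccc(OCc4ccccc4)c(OC)c3)SCCCS2)[C@H](O[C@@H]2C[C@H](C)CC[C@H]2C(C)C)O1 | intermediate
24 | (2R,3R)-2-(BF-methyl)-3-(2-Ar-1,3-dithian-2-yl)butane-1,4-diol | OC[C@H](Cc1cc(OC)c2c(c1)[C@H](COCc1ccccc1)[C@@H](c1ccc(OCc3ccccc3)c(OC)c1)O2)[C@@H](C1(c2ccc(OCc3ccccc3)c(OC)c2)SCCCS1)CO | intermediate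
25 | (2R,3R)-2-(Ar-methyl)-3-(BF-methyl)butane-1,4-diol | OC[C@H](Cc1cc(OC)c2c(c1)[C@H](COCc1ccccc1)[C@@H](c1ccc(OCc3ccccc3)c(OC)c1)O2)[C@@H](Cc1ccc(OCc2ccccc2)c(OC)c1)CO | intermediate
26 | (2R,3R)-2-(4-hydroxy-3-methoxybenzyl)-3-{[(2S,3R)-2-(4-hydroxy-3-methoxyphenyl)-3-(hydroxymethyl)-7-methoxy-2,3-dihydro-1-benzofuran-5-yl]methyl}butane-1,4-diol | COc1cc(C[C@@H](CO)[C@H](CO)Cc2cc(OC)c3c(c2)[C@H](CO)[C@@H](c2ccc(O)c(OC)c2)O3)ccc1O | target

## Step count and risks

Total: 16 steps. Longest linear sequence: 15 steps (steps 1–11 and 13–16); step 12 is a one-step side branch.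

Steps most likely to fail:

1. Step 13. C-Benzylation of the crowded enolate 22 (a quaternary dithianyl carbon sits next to the reacting α-carbon) may be slower than proton transfer or than ionisation and decay of the electron-rich bromide, and attack syn to the dithianyl group would erode the trans selectivity. Fallback, setting out from 19 and 20 and coming back at 25: the conjugate addition is run alone and 22 is protonated (NH4Cl, −78 °C) to give (4R,5R)-4-(2-Ar-1,3-dithian-2-yl)-5-(Men-oxy)oxolan-2-one F1. Desulfurisation (NiCl2·6H2O, NaBH4, MeOH/THF) gives (4R,5R)-4-(Ar-methyl)-5-(Men-oxy)oxolan-2-one F2. Its preformed lithium enolate F3 (LDA, THF/DMPU, −78 °C), now flanked only by a CH2Ar group, is benzylated with 18 anti to that group, the classical alkylation of 4-benzylbutyrolactones, to give (3R,4R,5R)-4-(Ar-methyl)-3-(BF-methyl)-5-(Men-oxy)oxolan-2-one F4. LiAlH4 as in step 14 converts this into 25, so steps 14 and 15 fall away.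

2. Step 8. The benzylic cation may lose a proton or expel formaldehyde (retro-Prins fragmentation of the 1,3-diol) instead of being captured, the formaldehyde equivalent released from the MOM group may tie up the diol as a cyclic formal, and capture by the phenol may not be fully trans-selective. Fallback, setting out from 3 and coming back at 15: the ring oxygen is joined to the arene instead of to the benzylic carbon, so no bond to a stereocentre is broken.
   - Phenol 3 is converted (Tf2O, pyridine, CH2Cl2) into methyl 3-methoxy-5-(prop-2-en-1-yl)-4-{[(trifluoromethyl)sulfonyl]oxy}benzoate F5.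
   - The operations of steps 4–7 follow unchanged: ozonolysis through the aldehyde methyl 3-methoxy-5-(2-oxoethyl)-4-{[(trifluoromethyl)sulfonyl]oxy}benzoate F6 and chlorite oxidation to 2-[3-methoxy-5-(methoxycarbonyl)-2-{[(trifluoromethyl)sulfonyl]oxy}phenyl]acetic acid F7; activation as its mixed pivalic anhydride F8 and acylation of 7 to the triflate analogue of imide 9 F9; boron enolisation to its Z-dibutylboron enolate F10 and aldol reaction with 10 to the triflate analogue of syn-aldol 12 F11; borohydride reduction to the triflate analogue of diol 13 F12.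
   - Pd-catalysed intramolecular aryl etherification (Pd(OAc)2, 2-di-tert-butylphosphino-2′,4′,6′-triisopropylbiphenyl, K3PO4, toluene, 80 °C) then closes the ring through the secondary carbinol oxygen with retention at the (1S) carbinol carbon, so the syn relationship from the aldol translates directly into the trans-(2S,3R) ring of 15. The primary hydroxyl could only form a four-membered ring and stays free.

3. Step 15. Nickel-mediated hydrogenolysis may not stop at the C–S bonds (cleavage of aryl benzyl ethers or of the benzylic C2–O1 bond), or C–S cleavage may stall at the hindered quaternary carbon. Fallback, setting out from 24 and coming back at 25: homolytic desulfurisation with Bu3SnH (excess) and AIBN in toluene at reflux, a radical chain in which stannyl radicals cleave the benzylic C–S bonds while C–O bonds are inert; this fallback makes no new compound (F0).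

## Further compounds

F1 | step 13 | (4R,5R)-4-(2-Ar-1,3-dithian-2-yl)-5-(Men-oxy)oxolan-2-one | O=C1C[C@@H](C2(c3ccc(OCc4ccccc4)c(OC)c3)SCCCS2)[C@H](O[C@@H]2C[C@H](C)CC[C@H]2C(C)C)O1
F2 | step 13 | (4R,5R)-4-(Ar-methyl)-5-(Men-oxy)oxolan-2-one | O=C1C[C@@H](Cc2ccc(OCc3ccccc3)c(OC)c2)[C@H](O[C@@H]2C[C@H](C)CC[C@H]2C(C)C)O1
F3 | step 13 | lithium enolate of F2 | [Li]OC1=C[C@@H](Cc2ccc(OCc3ccccc3)c(OC)c2)[C@H](O[C@@H]2C[C@H](C)CC[C@H]2C(C)C)O1
F4 | step 13 | (3R,4R,5R)-4-(Ar-methyl)-3-(BF-methyl)-5-(Men-oxy)oxolan-2-one | O=C1[C@H](Cc2cc(OC)c3c(c2)[C@H](COCc2ccccc2)[C@@H](c2ccc(OCc4ccccc4)c(OC)c2)O3)[C@@H](Cc2ccc(OCc3ccccc3)c(OC)c2)[C@H](O[C@@H]2C[C@H](C)CC[C@H]2C(C)C)O1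
F5 | step 8 | methyl 3-methoxy-5-(prop-2-en-1-yl)-4-{[(trifluoromethyl)sulfonyl]oxy}benzoate | COC(=O)c1cc(CC=C)c(OS(=O)(=O)C(F)(F)F)c(OC)c1
F6 | step 8 | methyl 3-methoxy-5-(2-oxoethyl)-4-{[(trifluoromethyl)sulfonyl]oxy}benzoate | COC(=O)c1cc(CC=O)c(OS(=O)(=O)C(F)(F)F)c(OC)c1
F7 | step 8 | 2-[3-methoxy-5-(methoxycarbonyl)-2-{[(trifluoromethyl)sulfonyl]oxy}phenyl]acetic acid | COC(=O)c1cc(CC(=O)O)c(OS(=O)(=O)C(F)(F)F)c(OC)c1
F8 | step 8 | mixed anhydride of F7 with pivalic acid | COC(=O)c1cc(CC(=O)OC(=O)C(C)(C)C)c(OS(=O)(=O)C(F)(F)F)c(OC)c1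
F9 | step 8 | methyl 3-{2-[(4S)-4-benzyl-2-oxo-1,3-oxazolidin-3-yl]-2-oxoethyl}-5-methoxy-4-{[(trifluoromethyl)sulfonyl]oxy}benzoate | COC(=O)c1cc(CC(=O)N2[C@@H](Cc3ccccc3)COC2=O)c(OS(=O)(=O)C(F)(F)F)c(OC)c1
F10 | step 8 | Z-dibutylboron enolate of F9 | CCCCB(CCCC)O/C(=C\c1cc(C(=O)OC)cc(OC)c1OS(=O)(=O)C(F)(F)F)N1[C@@H](Cc2ccccc2)COC1=O
F11 | step 8 | methyl 3-{(2S,3S)-1-[(4S)-4-benzyl-2-oxo-1,3-oxazolidin-3-yl]-3-[4-(benzyloxy)-3-methoxyphenyl]-3-hydroxy-1-oxopropan-2-yl}-5-methoxy-4-{[(trifluoromethyl)sulfonyl]oxy}benzoate | COC(=O)c1cc([C@H](C(=O)N2[C@@H](Cc3ccccc3)COC2=O)[C@H](O)c2ccc(OCc3ccccc3)c(OC)c2)c(OS(=O)(=O)C(F)(F)F)c(OC)c1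
F12 | step 8 | methyl 3-{(1S,2R)-1-[4-(benzyloxy)-3-methoxyphenyl]-1,3-dihydroxypropan-2-yl}-5-methoxy-4-{[(trifluoromethyl)sulfonyl]oxy}benzoate | COC(=O)c1cc([C@H](CO)[C@H](O)c2ccc(OCc3ccccc3)c(OC)c2)c(OS(=O)(=O)C(F)(F)F)c(OC)c1
F0 | step 15 | none | none
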